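Per day, in fractions of the charge: that is how to read these runs of a solid substrate stirred with reagent.

| flask | solid substrate | reagent | remark | time |
|---|---|---|---|---|
| south | 0.95 M | 0.57 M | run made earlier |  |
| south-west | 0.95 M | 2.3 M | run made earlier |  |
| south-east | 0.47 M | 1.14 M | run made earlier |  |
| flask | 0.95 M | 1.14 M |  | 4.0 d |

| run | time / d | solid substrate / % | mono adduct / % |
|---|---|---|---|
| south | 0.500 | 94.8 | 1.3 |
| south | 1.04 | 90.2 | 2.8 |
| south | 1.67 | 84.1 | 3.8 |
| south | 2.00 | 80.8 | 3.8 |
| south | 2.50 | 76.3 | 4.5 |
| south | 3.00 | 71.6 | 4.7 |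
| south-west | 0.208 | 97.9 | 1.0 |
| south-west | 0.625 | 93.0 | 0.7 |
| south-west | 1.04 | 89.0 | 1.1 |
| south-west | 1.67 | 82.2 | 1.2 |
| south-west | 2.50 | 73.4 | 0.9 |
| south-west | 3.00 | 68.2 | 1.3 |
| south-east | 0.250 | 93.9 | 1.8 |
| south-east | 0.833 | 82.7 | 3.5 |
| south-east | 1.67 | 65.6 | 4.2 |
| south-east | 2.50 | 49.2 | 5.4 |
| south-east | 3.00 | 38.7 | 5.6 |

(readings scatter by 0.3 percentage points)

- how much solid substrate there is at 4.0 d, in percent of the solid substrate charged (only what is still solid)
- how much mono adduct there is at 4.0 d, in percent of the solid substrate charged
- how much other mono adduct there is at 4.0 d, in percent of the solid substrate charged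
- how much bis adduct there is at 4.0 d, in percent of the solid substrate charged

- solid substrate is a solid; its amount is given per volume of the solution
- what was read earlier has a scatter of 0.3 percentage points, one standard deviation
- at the start none of the solid substrate is in solution

Per day, up to their last readings, south-east gave up 0.204 d⁻¹ of its charge and south 0.0947 d⁻¹: twice the fraction from a charge half as big, with twice the reagent. Raising the reagent from 0.57 M to 2.3 M at the same charge moves the fraction from 0.0947 d⁻¹ to just 0.106 d⁻¹. So dissolving looks like the rate-limiting step, and south-east, with the flask's reagent, gives the pace. Fold charge and time into one number: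

S = 61.3 % × (0.47 M / 0.95 M) × (4.0 d / 3.00 d) = 0.404

S, the dissolved fraction, is the part of the flask's charge that this pace carries off by the asked time. My reckoning leaves the rest, 59.6 %, as solid.

Is one number enough? Not for the adducts. At their last readings south had lost 28.4 % and south-west 31.8 %, yet they show 4.7 % and 1.3 % of mono adduct. S reads the solid and leaves the split open.

The forecast gave 60 % solid, 3.2 % mono adduct, 26 % other mono adduct and 10.8 % bis adduct, holding that “the other mono adduct dominates”.

The flask gives 59.7 % solid, 3.34 % mono adduct, 2.15 % other mono adduct and 24.8 % bis adduct.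

    reagent + mono adduct → bis adduct + by-product (k = 0.110 M⁻¹ h⁻¹)
    reagent + mono adduct → over-reaction product (k = 0.0430 M⁻¹ h⁻¹)
    starting material + reagent → mono adduct + by-product (k = 0.190 M⁻¹ h⁻¹)
    starting material + reagent → other mono adduct + by-product (k = 0.0620 M⁻¹ h⁻¹)
    reagent + other mono adduct → bis adduct + by-product (k = 0.0710 M⁻¹ h⁻¹)
    solid substrate ⇌ starting material, rate k6*(cs6 - [starting material]) while solid is left; crystals form when [starting material] > cs6 (solubility = 0.200 M, k = 0.0220 h⁻¹)

In this flask, dissolving has a net turnover of 40.3 % of the charge, beside S of 0.404. The forecast and the flask part on the adducts. In this flask at 4.00 d, starting material is used 3.1 times as fast by the step to mono adduct as by the step to other mono adduct. At 1.96 d, this flask makes mono adduct 1.06 times as fast as it uses it up, each step taken net. Stopped at 25 h, the same flask has S of 0.105, which leaves 89.5 %, and it holds 89.2 % solid.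

The runs are simulated for an exercise, and the scatter is random.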